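**Plan**
The target, 3-(3,4-dimethoxyphenyl)propyl 3-(3,4-dimethoxyphenyl)propanoate, is achiral: it has no stereocentre and no double-bond geometry, so no stereochemistry has to be set.
Retrosynthesis: the benzylic CH2 of the acid half (C3 of the propanoate) goes back to a ketone and the acid-side arene (ring A) to a 1,4-cyclohexadiene. Then the ring bonds C1–C2 and C5–C6 of ring A are cut (C1 carries the chain, C3 and C4 the methoxy groups), and last the ester C–O bond and the C2–C3 bond of the keto ester.
Enabling feature: in ring A the methoxy-bearing carbons C3 and C4 are adjacent and flanked by unsubstituted C2 and C5, which is the carbon skeleton of symmetric 2,3-dimethoxybuta-1,3-diene. C1 and C6 are the two carbons of a terminal alkyne, and the carbon attached to C1 can be a ketone that activates it.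
Forward: silylpropiolic acid is joined to Meldrum's acid, the alcohol half (ring B intact) is attached by alcoholysis, the alkyne is unmasked, ring A is closed by Diels–Alder addition, aromatised, and the ketone is reduced to CH2.

Key step: step 4

Remark: the terminal ynone β-keto ester is assumed to be a keto/enol mixture that equilibrates at the cycloaddition temperature; it is kept in solution and used at once.

Step 1
Reactants: 1 3-(trimethylsilyl)prop-2-ynoic acid; 2 Meldrum's acid (2,2-dimethyl-1,3-dioxane-4,6-dione)
Product: 3 5-[1-hydroxy-3-(trimethylsilyl)prop-2-yn-1-ylidene]-2,2-dimethyl-1,3-dioxane-4,6-dione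
Conditions: DCC (1.1 equiv), DMAP (1.2 equiv), CH2Cl2, −10 °C → rt; filtration, cold aq. KHSO4 wash
Reagents that add atoms: none
Why: Carbodiimide-mediated C-acylation of Meldrum's acid is general for carboxylic acids, and the silyl group shields the alkyne β-carbon from conjugate addition of DMAP, so the enolic acyl Meldrum's acid should form cleanly at low temperature.

Step 2
Reactants: 3 5-[1-hydroxy-3-(trimethylsilyl)prop-2-yn-1-ylidene]-2,2-dimethyl-1,3-dioxane-4,6-dione; 4 3-(3,4-dimethoxyphenyl)propan-1-ol
Product: 6 3-(3,4-dimethoxyphenyl)propyl 3-oxo-5-(trimethylsilyl)pent-4-ynoate, via acylketene 5 (not isolated)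
Conditions: 3 (1.1 equiv), PhMe, 85 °C
Reagents that add atoms: none
Why: Thermal fragmentation of the acyl Meldrum's acid should expel acetone and CO2 to give the acylketene, which the primary alcohol traps as the β-keto ester (acyl Meldrum's acid alcoholysis) under neutral conditions that leave the silyl ynone and the veratrole ring untouched.

Step 3
Reactants: 6 3-(3,4-dimethoxyphenyl)propyl 3-oxo-5-(trimethylsilyl)pent-4-ynoate
Product: 7 3-(3,4-dimethoxyphenyl)propyl 3-oxopent-4-ynoate
Conditions: TBAF (1.05 equiv), AcOH (2 equiv), THF, −20 → 0 °C; cold work-up, used directly as a solution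
Reagents that add atoms: none
Why: Fluoride-induced protodesilylation of the C(sp)–Si bond is very fast for a silyl ynone, and the acetic acid buffer at low temperature should protonate the acetylide at once and keep the medium too weakly basic for the β-keto ester to add to the freed ynone.

Step 4
Reactants: 7 3-(3,4-dimethoxyphenyl)propyl 3-oxopent-4-ynoate; 8 2,3-dimethoxybuta-1,3-diene
Product: 9 3-(3,4-dimethoxyphenyl)propyl 3-(4,5-dimethoxycyclohexa-1,4-dien-1-yl)-3-oxopropanoate
Conditions: 8 (3 equiv), BHT (cat.), PhMe, 90 °C, sealed tube under Ar; excess 8 removed in vacuo, crude 9 carried on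
Reagents that add atoms: none
Why: The electron-rich diene 8 (HOMO raised by two methoxy donors) and the keto tautomer of ynone 7 (alkyne LUMO lowered by the adjacent ketone) should combine in a concerted, suprafacial [4+2] cycloaddition of normal electron demand, the thermal Diels–Alder reaction. The closest known reaction type is the addition of 2,3-dialkoxybutadienes to acetylenic ketones and esters, which gives 1,2-dialkoxycyclohexa-1,4-dienes ready for dehydrogenation. The six-membered carbocycle closes intermolecularly by forming both new C–C bonds in one event, from the diene termini to the terminal and the internal alkyne carbon (future C5–C6 and C1–C2 of ring A), and no stereocentre arises. The step needs chemoselectivity for cycloaddition over conjugate addition or oligomerisation of the ynone, which neutral, aprotic, base-free conditions, excess diene and a radical inhibitor should secure, since keto and enol forms interconvert and only the keto form is drained. Regioselectivity is not at stake because the diene is twofold symmetric, and the reaction should stop at the 1:1 adduct because 9 holds no alkyne and its trisubstituted enone is a far poorer dienophile.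

Step 5
Reactants: 9 3-(3,4-dimethoxyphenyl)propyl 3-(4,5-dimethoxycyclohexa-1,4-dien-1-yl)-3-oxopropanoate
Product: 10 3-(3,4-dimethoxyphenyl)propyl 3-(3,4-dimethoxyphenyl)-3-oxopropanoate
Conditions: DDQ (1.05 equiv), PhMe, 0 °C → rt
Reagents that add atoms: none
Why: DDQ dehydrogenation of a 1,4-cyclohexadiene (hydride abstraction from a doubly allylic CH2, then proton loss) is driven by aromatisation and should be far faster at 0 °C than any attack on the benzylic positions of ring B or on the β-keto ester.

Step 6
Reactants: 10 3-(3,4-dimethoxyphenyl)propyl 3-(3,4-dimethoxyphenyl)-3-oxopropanoate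
Product: 12 3-(3,4-dimethoxyphenyl)propyl 3-(3,4-dimethoxyphenyl)propanoate, via benzylic alcohol 11 (not isolated)
Conditions: Et3SiH (3 equiv), TFA, rt → 50 °C
Reagents that add atoms: none
Why: In this ionic hydrogenation the protonated aryl ketone should take hydride to give the benzylic alcohol, which ionises to a cation stabilised by the para-methoxy group and is reduced a second time, a deoxygenation typical of electron-rich aryl ketones that spares the ester and the methyl ethers.

**Compound list**
1 | 3-(trimethylsilyl)prop-2-ynoic acid | C[Si](C)(C)C#CC(=O)O | starting material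
2 | Meldrum's acid (2,2-dimethyl-1,3-dioxane-4,6-dione) | CC1(C)OC(=O)CC(=O)O1 | starting material
3 | 5-[1-hydroxy-3-(trimethylsilyl)prop-2-yn-1-ylidene]-2,2-dimethyl-1,3-dioxane-4,6-dione | CC1(C)OC(=O)C(=C(O)C#C[Si](C)(C)C)C(=O)O1 | intermediate
4 | 3-(3,4-dimethoxyphenyl)propan-1-ol | COc1ccc(CCCO)cc1OC | starting material
5 | 5-(trimethylsilyl)pent-1-en-4-yne-1,3-dione (transient acylketene, formed in the flask) | O=C=CC(=O)C#C[Si](C)(C)C | intermediate
6 | 3-(3,4-dimethoxyphenyl)propyl 3-oxo-5-(trimethylsilyl)pent-4-ynoate | COc1ccc(CCCOC(=O)CC(=O)C#C[Si](C)(C)C)cc1OC | intermediate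
7 | 3-(3,4-dimethoxyphenyl)propyl 3-oxopent-4-ynoate | C#CC(=O)CC(=O)OCCCc1ccc(OC)c(OC)c1 | intermediate
8 | 2,3-dimethoxybuta-1,3-diene | COC(=C)C(=C)OC | starting material
9 | 3-(3,4-dimethoxyphenyl)propyl 3-(4,5-dimethoxycyclohexa-1,4-dien-1-yl)-3-oxopropanoate | COC1=C(OC)CC(C(=O)CC(=O)OCCCc2ccc(OC)c(OC)c2)=CC1 | intermediate
10 | 3-(3,4-dimethoxyphenyl)propyl 3-(3,4-dimethoxyphenyl)-3-oxopropanoate | COc1ccc(CCCOC(=O)CC(=O)c2ccc(OC)c(OC)c2)cc1OC | intermediate
11 | 3-(3,4-dimethoxyphenyl)propyl 3-(3,4-dimethoxyphenyl)-3-hydroxypropanoate (racemic, formed in the flask) | COc1ccc(CCCOC(=O)CC(O)c2ccc(OC)c(OC)c2)cc1OC | intermediate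
12 | 3-(3,4-dimethoxyphenyl)propyl 3-(3,4-dimethoxyphenyl)propanoate | COc1ccc(CCCOC(=O)CCc2ccc(OC)c(OC)c2)cc1OC | target

**Step count and risks**
Total step count: 6. Longest linear sequence: 6 steps (1 → 3 → 6 → 7 → 9 → 10 → 12).

Steps most likely to fail:

Step 4. Conjugate addition of the enolised β-keto ester to the ynone, or oligomerisation of the ynone, may outrun the cycloaddition. The acidic substrate may also trigger hydrolysis or polymerisation of the dienol ether. The fallback sets out from 8 and builds ring A on a dienophile that has no acidic methylene. Diene 8 and purchased but-3-yn-2-one are heated in toluene to give 1-(4,5-dimethoxycyclohexa-1,4-dien-1-yl)ethan-1-one F1. DDQ aromatises it to 1-(3,4-dimethoxyphenyl)ethan-1-one F2. C-acylation of the enolate with NaH and dimethyl carbonate gives methyl 3-(3,4-dimethoxyphenyl)-3-oxopropanoate F3. Transesterification with alcohol 4 in refluxing toluene, with removal of methanol, comes back to the route at 10.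

Step 3. The freed terminal ynone may self-condense through Michael addition of the β-keto ester enolate while fluoride is present, or degrade on concentration. The fallback sets out from 4 and unmasks the alkyne before the ketone exists. Acetylation (Ac2O, pyridine) gives 3-(3,4-dimethoxyphenyl)propyl acetate F4. Its lithium enolate (LDA, THF, −78 °C) adds to 3-(trimethylsilyl)propynal to give racemic 3-(3,4-dimethoxyphenyl)propyl 3-hydroxy-5-(trimethylsilyl)pent-4-ynoate F5. TBAF in THF removes the silyl group to give 3-(3,4-dimethoxyphenyl)propyl 3-hydroxypent-4-ynoate F6, which is neither a Michael acceptor nor carbon-acidic. Dess–Martin oxidation under neutral conditions comes back to the route at 7.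

Step 6. The reduction may stall at the benzylic alcohol or at the cinnamate formed from it by dehydration, and the benzylic cation may alkylate one of the electron-rich rings. The fallback sets out from 10 and replaces the ionic hydrogenation by a stepwise sequence. NaBH4 in MeOH at 0 °C gives 11 as an isolated compound. Dehydration with catalytic TsOH in refluxing toluene gives 3-(3,4-dimethoxyphenyl)propyl (E)-3-(3,4-dimethoxyphenyl)prop-2-enoate F7. Hydrogenation of the alkene (H2, Pd/C, EtOAc) comes back to the route at 12.

**Further compounds**
F1 | step 4 | 1-(4,5-dimethoxycyclohexa-1,4-dien-1-yl)ethan-1-one | COC1=C(OC)CC(C(C)=O)=CC1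
F2 | step 4 | 1-(3,4-dimethoxyphenyl)ethan-1-one | COc1ccc(C(C)=O)cc1OC
F3 | step 4 | methyl 3-(3,4-dimethoxyphenyl)-3-oxopropanoate | COC(=O)CC(=O)c1ccc(OC)c(OC)c1
F4 | step 3 | 3-(3,4-dimethoxyphenyl)propyl acetate | COc1ccc(CCCOC(C)=O)cc1OC
F5 | step 3 | 3-(3,4-dimethoxyphenyl)propyl 3-hydroxy-5-(trimethylsilyl)pent-4-ynoate (racemic) | COc1ccc(CCCOC(=O)CC(O)C#C[Si](C)(C)C)cc1OC
F6 | step 3 | 3-(3,4-dimethoxyphenyl)propyl 3-hydroxypent-4-ynoate (racemic) | C#CC(O)CC(=O)OCCCc1ccc(OC)c(OC)c1
F7 | step 6 | 3-(3,4-dimethoxyphenyl)propyl (E)-3-(3,4-dimethoxyphenyl)prop-2-enoate | COc1ccc(CCCOC(=O)/C=C/c2ccc(OC)c(OC)c2)cc1OC
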